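**Retrosynthetic overview**
1. Manumycin G (21) ⇒ Mizoroki–Heck union of vinyl epoxyquinol 13 with bromodienamide 20 (forms the middle of the lower triene).
2. 20 ⇒ key step: its cyclopentenone ring is made by a four- to five-membered ring expansion, an N-acyliminium-triggered 1,2-acyl shift in a 2-silyloxycyclobutanone built from 2-hydroxycyclobutanone 17 and N-acylformimidate 16 of bromodienoic acid 3.
3. 13 ⇒ vinyl Grignard addition (sets C-4) to epoxy quinone monoketal 10 ⇐ asymmetric phase-transfer epoxidation (sets C-5, C-6) of monoketal 9 ⇐ oxidative dearomatisation of anilide 8 (3-aminophenol + trienoic acid 6).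
4. 6 ⇒ Suzuki–Miyaura coupling of 3 with the alkenylboronate of 3-methylbut-1-yne; acid 3 (from glutaconaldehyde potassium salt) feeds both side chains.
5. Ring order: six-membered carbocycle (arene, dearomatised in step 5) → oxirane (step 6); in the second branch the cyclopentenone by ring expansion (step 10); the branches meet in step 11.

Core numbering used below: C-1 ring ketone, C-2 amide-bearing carbon, C-4 carbinol, C-5/C-6 epoxide. The target is (4S,5R,6S), with the hydroxyl syn to the epoxide oxygen.

Assumption: N-benzylcinchoninium chloride is taken to give the (5R,6S)-epoxide in step 6; if the antipode predominates, the pseudoenantiomeric N-benzylcinchonidinium chloride is used with nothing else changed.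

**Route**

Step 1
Reactants: 1 glutaconaldehyde potassium salt [potassium (1E,3E)-5-oxopenta-1,3-dien-1-olate]
Product: 2 (2E,4E)-5-bromopenta-2,4-dienal
Conditions: Ph3PBr2 (1.1 equiv), CH2Cl2, −10 °C → rt; then I2 (1 mol %), rt, dark
Reagents that add atoms: dibromotriphenylphosphorane, BrP(Br)(c1ccccc1)(c1ccccc1)c1ccccc1
Why: Deoxybromination of a vinylogous carboxylate (O-phosphonium formation, then addition–elimination by bromide); the conjugated E,E-dienal is the thermodynamic isomer and iodine equilibrates any 4Z material.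

Step 2
Reactants: 2 (2E,4E)-5-bromopenta-2,4-dienal
Product: 3 (2E,4E)-5-bromopenta-2,4-dienoic acid
Conditions: NaClO2, NaH2PO4, 2-methylbut-2-ene, t-BuOH/H2O, 0 °C → rt
Reagents that add atoms: sodium chlorite, [Na+].[O-]Cl=O
Why: Pinnick oxidation turns the enal into the acid without touching the vinyl bromide or the alkene geometry, the alkene additive scavenging hypochlorous acid.

Step 3
Reactants: 4 3-methylbut-1-yne; 3 (2E,4E)-5-bromopenta-2,4-dienoic acid
Product: 6 (2E,4E,6E)-8-methylnona-2,4,6-trienoic acid, via alkenylboronate 5 (not isolated)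
Conditions: 4 (1.5 equiv), catecholborane, 70 °C, sealed tube; then 3, Pd(PPh3)4 (3 mol %), 2 M aq NaOH, THF, 60 °C; acidic work-up
Reagents that add atoms: none
Why: syn-Hydroboration of the terminal alkyne gives the (E)-alkenylboronate and Suzuki–Miyaura coupling with the vinyl bromide (as its carboxylate) retains both alkene geometries, so 6E comes from the hydroboration and 2E,4E from 3.

Step 4
Reactants: 6 (2E,4E,6E)-8-methylnona-2,4,6-trienoic acid; 7 3-aminophenol
Product: 8 (2E,4E,6E)-N-(3-hydroxyphenyl)-8-methylnona-2,4,6-trienamide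
Conditions: DCC, HOBt (0.2 equiv), THF, 0 °C → rt
Reagents that add atoms: none
Why: Carbodiimide amide coupling; the aniline nitrogen is far more nucleophilic than the phenol oxygen, so acylation is N-selective.

Step 5
Reactants: 8 (2E,4E,6E)-N-(3-hydroxyphenyl)-8-methylnona-2,4,6-trienamide
Product: 9 (2E,4E,6E)-N-(6,6-dimethoxy-3-oxocyclohexa-1,4-dien-1-yl)-8-methylnona-2,4,6-trienamide
Conditions: PhI(OAc)2 (2.2 equiv), MeOH, −10 °C → rt
Reagents that add atoms: methanol, CO
Why: Two successive oxidative dearomatisations by the trivalent iodine reagent (phenol → 4-methoxyphenol → p-quinone monoketal), methanol adding para to the phenol oxygen each time, which puts the ketal next to the amide-bearing carbon and leaves the future C-4 as the free ketone.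

Step 6
Reactants: 9 (2E,4E,6E)-N-(6,6-dimethoxy-3-oxocyclohexa-1,4-dien-1-yl)-8-methylnona-2,4,6-trienamide
Product: 10 (2E,4E,6E)-N-[(1S,6R)-2,2-dimethoxy-5-oxo-7-oxabicyclo[4.1.0]hept-3-en-3-yl]-8-methylnona-2,4,6-trienamide
Conditions: t-BuOOH, aq NaOH, N-benzylcinchoninium chloride (20 mol %), toluene, 0 °C → rt; recrystallise
Reagents that add atoms: tert-butyl hydroperoxide, CC(C)(C)OO
Why: Weitz–Scheffer epoxidation under chiral phase-transfer catalysis; only the unsubstituted enone double bond is electrophilic (the other is a vinylogous imide), and the chiral ammonium–peroxide ion pair selects one enone face, setting C-5 (R) and C-6 (S) together as the cis-epoxide.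

Step 7
Reactants: 10 (2E,4E,6E)-N-[(1S,6R)-2,2-dimethoxy-5-oxo-7-oxabicyclo[4.1.0]hept-3-en-3-yl]-8-methylnona-2,4,6-trienamide; 11 vinylmagnesium bromide
Product: 12 (2E,4E,6E)-N-[(1S,5S,6R)-5-ethenyl-5-hydroxy-2,2-dimethoxy-7-oxabicyclo[4.1.0]hept-3-en-3-yl]-8-methylnona-2,4,6-trienamide
Conditions: CH2=CHMgBr (3 equiv), THF, −78 → −40 °C; then H2O (pH 7 phosphate buffer)
Reagents that add atoms: none
Why: Grignard 1,2-addition to the ketone (the first equivalent deprotonates the amide N–H); attack on the face anti to the epoxide oxygen of the magnesium-chelated epoxy ketone puts the new hydroxyl syn to the epoxide, which is C-4 (S).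

Step 8
Reactants: 12 (2E,4E,6E)-N-[(1S,5S,6R)-5-ethenyl-5-hydroxy-2,2-dimethoxy-7-oxabicyclo[4.1.0]hept-3-en-3-yl]-8-methylnona-2,4,6-trienamide
Product: 13 (2E,4E,6E)-N-[(1S,5S,6R)-5-ethenyl-5-hydroxy-2-oxo-7-oxabicyclo[4.1.0]hept-3-en-3-yl]-8-methylnona-2,4,6-trienamide
Conditions: montmorillonite K10 (acid-activated clay, idealised Al2Si4O10(OH)2·nH2O), wet CH2Cl2, rt
Reagents that add atoms: water, O
Why: Mild heterogeneous acid hydrolysis of the dimethyl ketal frees the enone without ionising the tertiary allylic alcohol or opening the epoxide; no stereocentre is touched.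

Step 9
Reactants: 3 (2E,4E)-5-bromopenta-2,4-dienoic acid; 14 ethyl formimidate hydrochloride
Product: 16 ethyl N-[(2E,4E)-5-bromopenta-2,4-dienoyl]methanimidate, via acid chloride 15 (not isolated)
Conditions: (COCl)2, DMF (cat.), CH2Cl2, 0 °C → rt, evaporate; then 14, Et3N (2.2 equiv), CH2Cl2, −20 → 0 °C
Reagents that add atoms: none
Why: N-Acylation of an imidate by an acid chloride gives the N-acylimidate, a one-carbon N-acyliminium precursor that already carries the side chain and the nitrogen of the future enaminone.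

Step 10
Reactants: 16 ethyl N-[(2E,4E)-5-bromopenta-2,4-dienoyl]methanimidate; 17 2-hydroxycyclobutan-1-one
Product: 20 (2E,4E)-5-bromo-N-(2-hydroxy-5-oxocyclopent-1-en-1-yl)penta-2,4-dienamide, via enediol bis-silyl ether 18 (not isolated), via silyloxycyclobutanone adduct 19 (not isolated)
Conditions: 17 (1.2 equiv), TMSOTf (3.0 equiv), i-Pr2NEt (2.2 equiv), CH2Cl2, 0 °C; then 16, −78 → −20 °C; then TFA (5 equiv), 0 °C → rt; H2O
Reagents that add atoms: none
Why: Proposed new method: in situ bis-silylation of 17 gives enediol ether 18, whose Mukaiyama–Mannich addition to the TMSOTf-activated N-acylimidate gives N,O-acetal 19; acid then ionises the ethoxy group to an N-acyliminium ion and the ring acyl carbon shifts 1,2 onto that carbon (driven by cyclobutane strain release and the push of the silyloxy group), expanding the four-membered ring to the five-membered 2-acylamino-1,3-dione, which enolises to 20 with no stereocentre formed; the closest known reactions are the geminal acylation of acetals with 1,2-bis(silyloxy)cyclobutene (aldol, then pinacol-type acyl shift) and N-acyliminium-triggered semipinacol ring expansions of cyclobutanols, neither shown with an N-acylimidate as the one-carbon partner.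

Step 11
Reactants: 13 (2E,4E,6E)-N-[(1S,5S,6R)-5-ethenyl-5-hydroxy-2-oxo-7-oxabicyclo[4.1.0]hept-3-en-3-yl]-8-methylnona-2,4,6-trienamide; 20 (2E,4E)-5-bromo-N-(2-hydroxy-5-oxocyclopent-1-en-1-yl)penta-2,4-dienamide
Product: 21 Manumycin G
Conditions: Pd2(dba)3 (5 mol %), [HP(t-Bu)3]BF4 (12 mol %), Cy2NMe (3 equiv), DMF, rt, dark
Reagents that add atoms: none
Why: Mizoroki–Heck coupling: oxidative addition of the dienyl bromide to zerovalent palladium with retention, insertion at the terminus of the monosubstituted vinyl group of 13, and syn β-hydride elimination (possible only away from the quaternary carbinol) give the new E-alkene; no stereocentre is affected.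

**Compound list**
1 | glutaconaldehyde potassium salt, potassium (1E,3E)-5-oxopenta-1,3-dien-1-olate | [K+].[O-]/C=C/C=C/C=O | starting material
2 | (2E,4E)-5-bromopenta-2,4-dienal | Br/C=C/C=C/C=O | intermediate
3 | (2E,4E)-5-bromopenta-2,4-dienoic acid | Br/C=C/C=C/C(=O)O | intermediate
4 | 3-methylbut-1-yne | CC(C)C#C | starting material
5 | 2-[(E)-3-methylbut-1-en-1-yl]-1,3,2-benzodioxaborole | CC(C)/C=C/B1Oc2ccccc2O1 | intermediate (not isolated)
6 | (2E,4E,6E)-8-methylnona-2,4,6-trienoic acid | CC(C)/C=C/C=C/C=C/C(=O)O | intermediate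
7 | 3-aminophenol | Nc1cccc(O)c1 | starting material
8 | (2E,4E,6E)-N-(3-hydroxyphenyl)-8-methylnona-2,4,6-trienamide | CC(C)/C=C/C=C/C=C/C(=O)Nc1cccc(O)c1 | intermediate
9 | (2E,4E,6E)-N-(6,6-dimethoxy-3-oxocyclohexa-1,4-dien-1-yl)-8-methylnona-2,4,6-trienamide | CC(C)/C=C/C=C/C=C/C(=O)NC1=CC(=O)C=CC1(OC)OC | intermediate
10 | (2E,4E,6E)-N-[(1S,6R)-2,2-dimethoxy-5-oxo-7-oxabicyclo[4.1.0]hept-3-en-3-yl]-8-methylnona-2,4,6-trienamide; (5R,6S) in core numbering | CC(C)/C=C/C=C/C=C/C(=O)NC1=CC(=O)[C@@H]2O[C@@H]2C1(OC)OC | intermediate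
11 | vinylmagnesium bromide | C=C[Mg]Br | starting material
12 | (2E,4E,6E)-N-[(1S,5S,6R)-5-ethenyl-5-hydroxy-2,2-dimethoxy-7-oxabicyclo[4.1.0]hept-3-en-3-yl]-8-methylnona-2,4,6-trienamide; hydroxyl syn to epoxide | CC(C)/C=C/C=C/C=C/C(=O)NC1=C[C@@](O)(C=C)[C@@H]2O[C@@H]2C1(OC)OC | intermediate
13 | (2E,4E,6E)-N-[(1S,5S,6R)-5-ethenyl-5-hydroxy-2-oxo-7-oxabicyclo[4.1.0]hept-3-en-3-yl]-8-methylnona-2,4,6-trienamide | CC(C)/C=C/C=C/C=C/C(=O)NC1=C[C@@](O)(C=C)[C@@H]2O[C@@H]2C1=O | intermediate
14 | ethyl formimidate hydrochloride | CCOC=N.Cl | starting material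
15 | (2E,4E)-5-bromopenta-2,4-dienoyl chloride | Br/C=C/C=C/C(Cl)=O | intermediate (not isolated)
16 | ethyl N-[(2E,4E)-5-bromopenta-2,4-dienoyl]methanimidate | Br/C=C/C=C/C(=O)N=COCC | intermediate
17 | 2-hydroxycyclobutan-1-one (racemic) | OC1CCC1=O | starting material
18 | 1,2-bis(trimethylsilyloxy)cyclobut-1-ene | C[Si](C)(C)OC1=C(O[Si](C)(C)C)CC1 | intermediate (not isolated)
19 | (2E,4E)-5-bromo-N-{ethoxy[2-oxo-1-(trimethylsilyloxy)cyclobutyl]methyl}penta-2,4-dienamide (diastereomer mixture, both centres lost in the next event) | Br/C=C/C=C/C(=O)NC(OCC)C1(O[Si](C)(C)C)CCC1=O | intermediate (not isolated)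
20 | (2E,4E)-5-bromo-N-(2-hydroxy-5-oxocyclopent-1-en-1-yl)penta-2,4-dienamide | Br/C=C/C=C/C(=O)NC1=C(O)CCC1=O | intermediate
21 | Manumycin G, (2E,4E,6E)-N-[(1S,5S,6R)-5-hydroxy-5-[(1E,3E,5E)-7-[(2-hydroxy-5-oxocyclopent-1-en-1-yl)amino]-7-oxohepta-1,3,5-trien-1-yl]-2-oxo-7-oxabicyclo[4.1.0]hept-3-en-3-yl]-8-methylnona-2,4,6-trienamide | CC(C)/C=C/C=C/C=C/C(=O)NC1=C[C@@](O)(/C=C/C=C/C=C/C(=O)NC2=C(O)CCC2=O)[C@@H]2O[C@@H]2C1=O | target

**Step count**
Total: 11 steps. Longest linear sequence: 9 steps (steps 1–8 and 11; 1 → 2 → 3 → 6 → 8 → 9 → 10 → 12 → 13 → 21).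

**Three steps most likely to fail, with fallbacks**

Step 10 (proposed ring expansion). The N-acyliminium ion may be hydrolysed or take up a second enol ether before the acyl shift, and in situ silylation of 17 may give some of the wrong enol ether. The fallback uses known chemistry and sets out from 3. Acid 3 is converted into acid chloride 15 as in step 9 and added to commercial 2-amino-3-hydroxycyclopent-2-en-1-one hydrochloride (free base NC1=C(O)CCC1=O) in pyridine/CH2Cl2 at 0 °C → rt. Direct N-acylation of the vinylogous amide (any O-acyl isomer migrates to nitrogen on warming) gives 20, where the fallback comes back to the route, replacing steps 9 and 10. No compound outside the list is made on this way (F0).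

Step 11 (Heck coupling). The epoxyquinol is base- and light-sensitive, insertion into the hindered vinyl carbinol may be slow, and the polyene may isomerise. The fallback sets out from 10 and comes back at 21, using a Stille coupling in place of the Heck reaction. HC≡CMgBr (THF, −78 °C) adds to 10 anti to the epoxide to give the ethynyl carbinol F1. Bu3SnH with PdCl2(PPh3)2 (THF, 0 °C) hydrostannylates the alkyne syn, with tin on the terminal carbon, to give the (E)-vinylstannane F2. Montmorillonite K10 in wet CH2Cl2 frees the enone to give the stannyl epoxyquinol F3. F3 and 20 are then joined with PdCl2(MeCN)2 in DMF at rt, base-free, to give 21.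

Step 6 (asymmetric epoxidation). Enantioselectivity and yield under phase-transfer control are the concern. The fallback sets out from 9 and comes back at 13, using auxiliary control in place of catalyst control. Transketalisation of 9 with (2R,4R)-pentane-2,4-diol (BF3·OEt2 cat., DME; the antipodal diol if the facial sense proves opposite) gives the spiroketal dienone F4. t-BuOOH/DBU in THF epoxidises the enone face left open by the axial methyl group to give the epoxy spiroketal F5, with the minor diastereomer removed by chromatography. CH2=CHMgBr (THF, −78 °C) adds anti to the epoxide to give the vinyl carbinol spiroketal F6. Montmorillonite K10 in wet CH2Cl2 removes the diol ketal and returns 13.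

**Further compounds**
F0 | step 10 | none | none
F1 | step 11 | (2E,4E,6E)-N-[(1S,5R,6R)-5-ethynyl-5-hydroxy-2,2-dimethoxy-7-oxabicyclo[4.1.0]hept-3-en-3-yl]-8-methylnona-2,4,6-trienamide | CC(C)/C=C/C=C/C=C/C(=O)NC1=C[C@@](O)(C#C)[C@@H]2O[C@@H]2C1(OC)OC
F2 | step 11 | (2E,4E,6E)-N-[(1S,5R,6R)-5-hydroxy-2,2-dimethoxy-5-[(E)-2-(tributylstannyl)ethenyl]-7-oxabicyclo[4.1.0]hept-3-en-3-yl]-8-methylnona-2,4,6-trienamide | CC(C)/C=C/C=C/C=C/C(=O)NC1=C[C@@](O)(/C=C/[Sn](CCCC)(CCCC)CCCC)[C@@H]2O[C@@H]2C1(OC)OC
F3 | step 11 | (2E,4E,6E)-N-[(1S,5R,6R)-5-hydroxy-2-oxo-5-[(E)-2-(tributylstannyl)ethenyl]-7-oxabicyclo[4.1.0]hept-3-en-3-yl]-8-methylnona-2,4,6-trienamide | CC(C)/C=C/C=C/C=C/C(=O)NC1=C[C@@](O)(/C=C/[Sn](CCCC)(CCCC)CCCC)[C@@H]2O[C@@H]2C1=O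
F4 | step 6 | (2E,4E,6E)-N-[(2R,4R)-2,4-dimethyl-9-oxo-1,5-dioxaspiro[5.5]undeca-7,10-dien-7-yl]-8-methylnona-2,4,6-trienamide (9 with the (2R,4R)-pentane-2,4-diyl ketal in place of the two methoxy groups) | CC(C)/C=C/C=C/C=C/C(=O)NC1=CC(=O)C=CC12O[C@H](C)C[C@@H](C)O2
F5 | step 6 | 10 with the (2R,4R)-pentane-2,4-diyl ketal in place of the two methoxy groups; (5R,6S)-cis-epoxide in core numbering | CC(C)/C=C/C=C/C=C/C(=O)NC1=CC(=O)[C@@H]2O[C@@H]2C13O[C@H](C)C[C@@H](C)O3
F6 | step 6 | 12 with the (2R,4R)-pentane-2,4-diyl ketal in place of the two methoxy groups; (4S,5R,6S) in core numbering, hydroxyl syn to epoxide | CC(C)/C=C/C=C/C=C/C(=O)NC1=C[C@@](O)(C=C)[C@@H]2O[C@@H]2C13O[C@H](C)C[C@@H](C)O3
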